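Readings and results were generated by integration with constants of no real substance, and the scatter is random.

I read the three flasks at 3.0 min, 6.0 min and 12 min, so I ask first whether each reading falls before or after the reaction stops.

| setting | Thursday's | noon | summer | spring |
|---|---|---|---|---|
| substrate | 5.0 × 10⁻⁴ M | 5.0 × 10⁻⁴ M | 5.0 × 10⁻⁴ M | 5.0 × 10⁻⁴ M |
| reagent | 0.52 mM | 0.350 mM | 0.350 mM | 0.350 mM |
| free catalyst | 3.8 µM | 3.8 µM | 3.8 µM | 3.8 µM |
| remark | run made earlier |  |  |  |
| time |  | 3.0 min | 6.0 min | 12 min |

Thursday's run (percent of the substrate charged)

| time / s | catalyst intermediate C / % | product / % | catalyst intermediate D / % | substrate / % |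
|---|---|---|---|---|
| 10.0 | 0.6 | 2.8 | 0.1 | 96.1 |
| 25.0 | 0.4 | 8.2 | 0 | 91.0 |
| 50.0 | 0.8 | 17.2 | 0.1 | 82.9 |

(scatter of a reading: 0.5 percentage points)

- the analysis behind the earlier runs scatters by 0.5 percentage points, standard deviation

- which of these there is most of at the end, counted by the substrate in it, noon (product / catalyst intermediate D / catalyst intermediate C / substrate)
- which of these there is most of at the end, counted by the substrate in it, summer (product / catalyst intermediate D / catalyst intermediate C / substrate)
- which of these there is most of at the end, counted by the substrate in it, spring (product / catalyst intermediate D / catalyst intermediate C / substrate)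
- the largest of these amounts at the end, in percent of the substrate charged, noon
- the largest of these amounts at the end, in percent of the substrate charged, summer
- the largest of these amounts at the end, in percent of the substrate charged, spring

I assume one reagent is used per product. Then reagent is the limiting reagent, at 0.700 equivalents, and the three flasks share one end state: product at 70.0% of the substrate charged, with substrate holding the rest.

Which numbers must I know well? The catalyst charge is 0.760% of the substrate charge, so I need not know C and D closely, since substrate bound on catalyst counts for about that share. The reagent charge must be good: in my reckoning the ceiling is that charge divided by the substrate charge. The rate of product formation leaves the ceiling alone and matters for a flask read near the moment the reagent is used up, but not for one read well past it.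

Now the rate itself. Thursday's product rises by 14 percentage points between 10.0 s and 50.0 s, with a scatter of 0.5 points on each reading. Its two stretches give 0.108 mM min⁻¹ and 0.108 mM min⁻¹, and the whole run gives 0.108 mM min⁻¹. That run cannot show the reagent order, but I commit to this steady rate. The fill time, the reagent charge divided by this rate, is then 3.24 min. Summer is read at 1.85 times the fill time and spring at 3.70 times it, so both should stand at the ceiling. Noon is read just short of it, and I reckon 64.8% product there, more than the remaining substrate.

The forecast says substrate at 63% for noon, product at 57% for summer and product at 67% for spring. Its grounds are these: “I guess the slow step is C + reagent, so the rate falls as reagent is consumed”. There it differs from my steady rate.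

The flasks give product at 56.1% for noon, product at 70.0% for summer and product at 70.0% for spring.

    catalyst intermediate C → released group + catalyst intermediate D (k = 0.560 s⁻¹)
    catalyst intermediate D → free catalyst + product (k = 46.0 s⁻¹)
    substrate + catalyst intermediate B → catalyst intermediate C (k = 7.40 × 10⁵ L mol⁻¹ s⁻¹)
    catalyst intermediate A → catalyst intermediate B (k = 2.80 s⁻¹)
    reagent + free catalyst → catalyst intermediate A (k = 22000 L mol⁻¹ s⁻¹)

Summer, at 1.85 fill times, stands at the ceiling with reagent at 0%. Noon, at 0.926 fill times, reaches 86.6% of my reckoned product. Now take the neighbouring flask, noon with 0.0020 M of substrate. Its reagent charge is unchanged, so with the same rate its fill time stays 3.24 min. Its ceiling is 17.5%, and the reckoning gives 16.2% at 3.0 min. That flask holds 14.0% product, and its reagent stands at 19.0% of its charge, against 19.1% in noon.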